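Remark on the chemistry: the target is achiral. The racemic intermediates (21 and the transient 33 and 35) lose their stereocentres in step 16, so no stereocontrol is needed.

## Analysis of the target

The target is a linear trimer of three hexasubstituted phloroglucinol rings joined by two methylene bridges; it has no ring fusion, no stereocentre and no symmetry. Ring B, the central ring, carries an acetyl group at C1, hydroxyls at C2, C4 and C6, and the bridges at C3 (to ring A) and C5 (to ring C). Rings A and C are constitutional isomers: each has butanoyl, methyl, one methoxy and two hydroxyl groups. In ring A the methoxy group is para to the ketone and the bridge lies between methoxy and hydroxyl. In ring C the methoxy group is ortho to the ketone and the bridge lies between two hydroxyls. The sensitive features are seven free phenols (oxidation, O- versus C-alkylation), three chelated aryl ketones, and above all the two diarylmethane links, which in polyhydroxylated rings are cleaved and re-formed under acid or base, so that unsymmetrical oligomers scramble. The difficulty is therefore the order A–B–C: a formaldehyde-type or quinone methide coupling cannot place two different, isomeric outer rings on the two equivalent carbons of a central acylphloroglucinol without statistical mixtures, and each outer ring needs its own defined O-methylation. The strategy rests on ring B itself: its six carbons come from a four-carbon vinylketene (C4, C3, C2, C1, with C3 already bonded to the ring A methylene) and a two-carbon silyl ynol ether (C5, C6, with C5 already bonded to the ring C methylene). Both bridges are thus in place before the central ring exists, and the acetyl group is added last at the only free carbon, C1.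

## Retrosynthetic reasoning

The target 39 is taken back to its pentabenzyl ether 38. Hydrogenolysis is neutral, so the free heptaphenol is released under conditions that cannot move a bridge. Cutting the C1–acetyl bond of ring B in 38 gives 37, in which C1 is the single unsubstituted carbon of the three core rings and lies between two oxygen-bearing carbons; a Friedel–Crafts acetylation has only one place to go. 37 comes from 36 by cleavage of two silicon–oxygen bonds, which frees the C6 hydroxyl of ring B and, through the enol ether, the ring C ketone in one operation. No redox step is then needed after the central ring has been made.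

Ring B of 36 is cut at C4–C5 and C6–C1 (the cycloaddition bonds) and at C3–C4 (the electrocyclisation bond). This gives cyclobutenone 21, which holds C4, C3, C2, C1 and the ring A unit, and silyl ynol ether 31, which holds C5, C6 and the ring C unit. This cut is preferred to any bridge disconnection because it divides the molecule into halves of similar size and leaves each methylene attached to its outer ring by a bond that already exists. It also replaces the unselective double benzylation of a central trihydroxybenzene ring by a ring synthesis whose regiochemistry is set by polarity. The forward reaction must open 21, combine the vinylketene with 31 in the right orientation and aromatise, under neutral thermal conditions that benzyl ethers, the silyl enol ether and the ketone tolerate. The one carbon it leaves unsubstituted, C1, is the carbon that later takes the acetyl group.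

Cyclobutenone 21 is cut across the four-membered ring into ketene 20 and benzyl ethynyl ether 19, a [2+2] retron in which the ketene carbonyl carbon becomes C4 of ring B and the substituted ketene carbon becomes C3. The oxygen on C3 of the cyclobutenone (C2 of ring B) is carried as a benzyl ether and not as a silyl ether. The vinylogous benzyl ester is robust to chromatography, the benzyl group leaves in the last step with the other four, and 19 is reached in two steps from 13 and 14 through 16. Ketene 20 is generated from acid chloride 12, and this from acid 11.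

The side chain of 11 is cut between its benzylic carbon and the carbon next to the carboxyl group, giving aldehyde 7 and Meldrum's acid 8. A reductive condensation adds two carbons at the right saturation level in one step, without a catalytic hydrogenation that would endanger the benzyl ethers. Aldehyde 7 is the dibenzyl ether of 6; 6 arises from 4 by formylation at its only free ring carbon; 4 is the para O-methyl ether of 3; and 3 comes from 1 and 2 by C-acylation. The order acylation, para-selective methylation, formylation sets ring A: the ketone makes the para hydroxyl the most reactive one, and the last free carbon is then flanked by methoxy and hydroxyl.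

Silyl ynol ether 31 is cut at the triple bond back to ester 28. The ester carbonyl carbon becomes C6 of ring B and the inserted carbon becomes C5, so the arylacetic ester already holds the ring C bridge. The ring C ketone cannot pass through the organolithium chemistry of this homologation and is masked as the (Z)-silyl enol ether. Compared with a protected carbinol this keeps the oxidation level, so no oxidation is needed beside an electron-rich central ring, and it avoids a 2,4,6-trialkoxybenzylic ether that would ionise under acid. The aryl–methylene bond of 28 is cut to bromide 26 and zinc enolate 27, and 26 comes from ketone 24 by enol silylation.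

Bromide 24 is traced to 23 (bromine removed from the only free ring position), 23 to phenol 22 (methyl removed from oxygen) and 22 to the common triol 3 (two benzyl groups removed). Here the forward order is benzylation first: the para hydroxyl and the less hindered ortho hydroxyl of 3 are alkylated, the hydroxyl held between ketone and methyl group remains and then receives the methyl group, and the last free carbon, between the two benzyloxy groups, becomes the bridge carbon. Rings A and C thus diverge from 3 only through the order of the same kinds of operation.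

## Alternatives that were turned down

Alternative 1: Ring C is disconnected inside its own carbocycle, at the bond between the bridge-bearing carbon and a hydroxyl-bearing carbon. This leads to pyranone A1, whose C6 carries a two-carbon tether to a complete, benzyl-protected A–B unit. In the forward direction hot basic alcohol opens the lactone to a keto ester, and the ketone enolate on the tether side condenses with the ester to give resorcinol A2, with methoxy, methyl and bridge in place and the butanoyl carbon free.
- For: no ynol ether or cyclobutenone is needed, the reagents are trivial, and the ring C methoxy group is fixed by the vinylogous ester of A1. That is a cleaner answer to the ring C oxygen pattern than the selective alkylations of steps 10 and 11.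
- Against: A1 presupposes the unsymmetrical A–B diarylmethane, so the central problem is moved, not solved. The acetyl and butanoyl ketones must survive hot base, and the opened chain has a second, vinylogous enolate site. The butanoyl group must then enter by Lewis-acid acylation ortho to a methoxy group in the presence of five benzyl ethers.
- Comparison: the route is linear, because ring C is grown on the whole A–B fragment. The chosen strategy gives up the built-in methoxy regiochemistry and offers instead a convergent union of two halves made in parallel, in a neutral bond-forming event.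

Alternative 2: Ring C is again the ring that is made, by a three-bond cut that gives cyclobutenone A3 (2-methyl, 3-silyloxy, the A–B benzyl group on C4) and methoxyethyne A4. Heating them gives phenol A5 with the butanoyl carbon unsubstituted.
- For: it uses the same pericyclic chemistry as the chosen route and is mechanistically as strong. It is stronger on two points: the small alkyne A4 can be used in large excess to drive the bimolecular step, and it delivers the ring C methoxy group in a defined position.
- Against: A3 is a trisubstituted cyclobutenone that must be built on the complete A–B diarylmethane, whose construction is the unsolved part. A4 is a low-boiling, unstable reagent that must be held in a sealed vessel at the ring-opening temperature. A late butanoylation ortho to methoxy is still required.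
- Comparison: the benzannulation adds only two carbons at the end of a linear sequence. The chosen route uses the same reaction as the fragment coupling itself, so its risk buys the whole A–B–C connectivity.

Alternative 3: Ring A is disconnected in the same way into cyclobutenone A6 (3-methoxy, 4-methyl, the B–C benzyl group on C2) and (triisopropylsilyloxy)ethyne A7. Heating gives phenol A8, whose free carbon lies between a hydroxyl and a silyloxy group.
- For: it has the best late acylation of the three. After desilylation the butanoyl group enters between two hydroxyls, the most reactive and least ambiguous site. Methoxy and methyl of ring A are placed by the cyclobutenone and not by selective O-methylation as in step 2.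
- Against: A6 needs the B–C diarylmethane with the acetyl group already on ring B, so an unsymmetrically substituted central ring must again be made by other means. A7 is less accessible than the ester-derived ynol ether 31. In A6 the large substituent sits on the ketene α-carbon, which should slow the cycloaddition more than a substituent on C4 does.
- Comparison: the sequence is linear, as in alternative 2. The chosen route concedes the selective methylation of ring A, a well-behaved para-selective alkylation, and in exchange forms both bridges by construction.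

Key step: step 16

Abbreviations used in names (attachment through C1 of the phenyl ring):
- ArA = 2,4-bis(benzyloxy)-3-butanoyl-6-methoxy-5-methylphenyl
- ArC = 2,6-bis(benzyloxy)-4-methoxy-3-methyl-5-[(1Z)-1-(triisopropylsilyloxy)but-1-en-1-yl]phenyl
- ArC′ = 2,6-bis(benzyloxy)-3-butanoyl-4-methoxy-5-methylphenyl

## Steps

Step 1
Reactants: 1 2-methylbenzene-1,3,5-triol; 2 butanoyl chloride
Product: 3 1-(2,4,6-trihydroxy-3-methylphenyl)butan-1-one
Conditions: AlCl3, PhNO2–CH2Cl2, 0 °C to rt
Reagents that add atoms: none
Why: Friedel–Crafts C-acylation of the phloroglucinol; the two free ring carbons of 1 are equivalent, so only one monoacyl product can form, and the chelated ketone deactivates the ring towards a second acylation.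

Step 2
Reactants: 3 1-(2,4,6-trihydroxy-3-methylphenyl)butan-1-one
Product: 4 1-(2,6-dihydroxy-4-methoxy-3-methylphenyl)butan-1-one (aspidinol)
Conditions: Me2SO4 (1.0 equiv), K2CO3 (1.0 equiv), acetone, rt to 40 °C
Reagents that add atoms: dimethyl sulfate, COS(=O)(=O)OC
Why: Williamson-type O-methylation of the most acidic, non-chelated hydroxyl para to the ketone; the two ortho hydroxyls are held in hydrogen bonds to the carbonyl and react more slowly, so one equivalent of alkylating agent should give mainly the 4-methyl ether.

Step 3
Reactants: 4 1-(2,6-dihydroxy-4-methoxy-3-methylphenyl)butan-1-one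
Product: 6 3-butanoyl-2,4-dihydroxy-6-methoxy-5-methylbenzaldehyde, via iminium chloride 5 (not isolated)
Conditions: POCl3, DMF, EtOAc, 0 °C to rt; then H2O, 50 °C
Reagents that add atoms: N,N-dimethylformamide, CN(C)C=O; water, O
Why: Vilsmeier–Haack formylation; ring carbon 5 of 4 is the only unsubstituted position and is activated by the flanking methoxy and hydroxyl groups, so the site is unambiguous, and aqueous hydrolysis of the iminium salt releases the aldehyde.

Step 4
Reactants: 6 3-butanoyl-2,4-dihydroxy-6-methoxy-5-methylbenzaldehyde
Product: 7 2,4-bis(benzyloxy)-3-butanoyl-6-methoxy-5-methylbenzaldehyde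
Conditions: BnBr (2.5 equiv), K2CO3, DMF, 60 °C
Reagents that add atoms: benzyl bromide, BrCc1ccccc1
Why: Williamson ether synthesis; both hydroxyls are chelated and hindered, hence the polar aprotic solvent, excess halide and mild heating, and because every ring carbon is substituted C-alkylation would require dearomatisation and should not compete.

Step 5
Reactants: 7 2,4-bis(benzyloxy)-3-butanoyl-6-methoxy-5-methylbenzaldehyde; 8 Meldrum's acid (2,2-dimethyl-1,3-dioxane-4,6-dione)
Product: 11 3-(ArA)propanoic acid, via arylidene Meldrum's acid 9 (not isolated), via arylmethyl Meldrum's acid 10 (not isolated)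
Conditions: HCO2H–Et3N (5:2), 95–100 °C
Reagents that add atoms: none
Why: Tandem Knoevenagel condensation, conjugate reduction of the electron-poor alkylidene by formate (transfer hydrogenation) and hydrolysis–decarboxylation in one flask; the hindered, non-conjugated aryl ketone and the benzyl ethers are inert to the formate medium, which is why this is preferred to an olefination followed by catalytic hydrogenation.

Step 6
Reactants: 11 3-(ArA)propanoic acid
Product: 12 3-(ArA)propanoyl chloride
Conditions: (COCl)2, cat. DMF, CH2Cl2, 0 °C to rt; concentrated and used at once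
Reagents that add atoms: oxalyl chloride, O=C(Cl)C(=O)Cl
Why: Standard acid chloride formation with only volatile by-products; the chloride is the ketene precursor and is used without storage so that it cannot lactonise onto the ortho benzyloxy group.

Step 7
Reactants: 13 benzyl alcohol; 14 trichloroethene
Product: 16 benzyl (E)-1,2-dichlorovinyl ether, via dichloroethyne 15 (not isolated)
Conditions: KH, THF, 0 °C; then 14, −50 °C to rt
Reagents that add atoms: none
Why: The alkoxide dehydrochlorinates trichloroethene to dichloroethyne and then adds to it in anti fashion to give the (E)-dichlorovinyl ether, the established entry to ynol ethers from alcohols.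

Step 8
Reactants: 16 benzyl (E)-1,2-dichlorovinyl ether
Product: 19 benzyl ethynyl ether, via chloroethynyl benzyl ether 17 (not isolated), via lithium benzyloxyacetylide 18 (not isolated)
Conditions: n-BuLi (2.2 equiv), THF, −78 to −40 °C; then MeOH, −78 °C; kept cold and used as an ethereal solution
Reagents that add atoms: none
Why: Base-induced β-elimination of HCl and then chlorine–lithium exchange give the lithium alkoxyacetylide, which is protonated at low temperature; the terminal ynol ether is kept below room temperature because benzyl alkynyl ethers rearrange on warming.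

Step 9
Reactants: 12 3-(ArA)propanoyl chloride; 19 benzyl ethynyl ether
Product: 21 racemic 3-(benzyloxy)-4-(ArA-methyl)cyclobut-2-en-1-one, via ketene 20 (not isolated)
Conditions: 19 (3 equiv), Et3N (slow addition), Et2O, 0 °C to rt
Reagents that add atoms: none
Why: Dehydrochlorination of 12 gives the monosubstituted ketene 20, which undergoes thermal [2+2] cycloaddition with the alkoxyalkyne; the electrophilic ketene carbon bonds to the nucleophilic terminal alkyne carbon, which puts the benzyloxy group on C3 and the ring A benzyl group on the sp3 carbon C4. The C4 stereocentre forms as a racemate and is destroyed in step 16.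

Step 10
Reactants: 3 1-(2,4,6-trihydroxy-3-methylphenyl)butan-1-one
Product: 22 1-[2,4-bis(benzyloxy)-6-hydroxy-5-methylphenyl]butan-1-one
Conditions: BnBr (2.1 equiv), K2CO3, acetone, reflux
Reagents that add atoms: benzyl bromide, BrCc1ccccc1
Why: Williamson etherification; the para hydroxyl reacts first, and of the two chelated ortho hydroxyls the one next to the unsubstituted ring carbon is more accessible, so the hydroxyl flanked by ketone and methyl group should remain, as is usual in partial alkylation of C-methylated acylphloroglucinols.

Step 11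
Reactants: 22 1-[2,4-bis(benzyloxy)-6-hydroxy-5-methylphenyl]butan-1-one
Product: 23 1-[2,4-bis(benzyloxy)-6-methoxy-5-methylphenyl]butan-1-one
Conditions: MeI, K2CO3, DMF, 50 °C
Reagents that add atoms: iodomethane, CI
Why: O-Methylation of the remaining chelated phenol under forcing Williamson conditions; a carbonate base is used so that the ketone is not enolised and C-methylated.

Step 12
Reactants: 23 1-[2,4-bis(benzyloxy)-6-methoxy-5-methylphenyl]butan-1-one
Product: 24 1-[2,4-bis(benzyloxy)-3-bromo-6-methoxy-5-methylphenyl]butan-1-one
Conditions: NBS, MeCN, 0 °C to rt, dark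
Reagents that add atoms: N-bromosuccinimide, O=C1CCC(=O)N1Br
Why: Electrophilic aromatic bromination at the single free ring carbon, ortho to both benzyloxy groups and para to the methoxy group; polar, radical-free conditions leave the benzylic positions and the ketone α-carbon untouched.

Step 13
Reactants: 24 1-[2,4-bis(benzyloxy)-3-bromo-6-methoxy-5-methylphenyl]butan-1-one
Product: 26 [(1Z)-1-(2,4-bis(benzyloxy)-3-bromo-6-methoxy-5-methylphenyl)but-1-en-1-yl]oxy-triisopropylsilane, via potassium enolate 25 (not isolated)
Conditions: KHMDS, THF, −78 °C; TIPSOTf, −78 to 0 °C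
Reagents that add atoms: triisopropylsilyl trifluoromethanesulfonate, CC(C)[Si](OS(=O)(=O)C(F)(F)F)(C(C)C)C(C)C
Why: Kinetic enolisation and O-silylation; the twisted, di-ortho-substituted aryl group acts as a bulky substituent and should favour the Z enolate. The enol ether masks the ketone at its own oxidation level against the organolithium reagents of step 15 and is later removed by fluoride together with the aryl silyl ether.

Step 14
Reactants: 26 the (Z)-silyl enol ether bromide; 27 bromo(2-ethoxy-2-oxoethyl)zinc
Product: 28 ethyl (ArC)acetate
Conditions: 27 (2 equiv), Pd2(dba)3 (2.5 mol %), XPhos (10 mol %), THF, 65 °C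
Reagents that add atoms: none
Why: Palladium-catalysed coupling of an aryl bromide with a Reformatsky reagent (Negishi-type arylation of a zinc ester enolate); a bulky biarylphosphine on zerovalent palladium is chosen for the electron-rich, di-ortho-substituted bromide, and the neutral zinc enolate leaves the silyl enol ether intact.

Step 15
Reactants: 28 ethyl (ArC)acetate
Product: 31 [3-(ArC)prop-1-yn-1-yl]oxy-triisopropylsilane, via dibromo enolate 29 (not isolated), via lithium ynolate 30 (not isolated)
Conditions: CH2Br2, LiTMP, THF, −78 °C; LiHMDS, −78 to −20 °C; n-BuLi, −78 °C to rt; TIPSOTf, −78 to 0 °C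
Reagents that add atoms: dibromomethane, BrCBr; triisopropylsilyl trifluoromethanesulfonate, CC(C)[Si](OS(=O)(=O)C(F)(F)F)(C(C)C)C(C)C
Why: Kowalski ester homologation stopped at the ynolate: dibromomethyllithium adds to the ester, the derived dibromo enolate undergoes bromine–lithium exchange and 1,2-shift of the arylmethyl group to ynolate 30, and the bulky silyl triflate silylates it on oxygen. Addition of the carbenoid at −78 °C should outrun enolisation of the arylacetate.

Step 16
Reactants: 21 racemic 3-(benzyloxy)-4-(ArA-methyl)cyclobut-2-en-1-one; 31 [3-(ArC)prop-1-yn-1-yl]oxy-triisopropylsilane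
Product: 36 6-(ArA-methyl)-5-(benzyloxy)-2-(ArC-methyl)-3-(triisopropylsilyloxy)phenol, via vinylketene 32 (not isolated), via vinylcyclobutenone 33 (not isolated), via dienylketene 34 (not isolated), via cyclohexadienone 35 (not isolated)
Conditions: 21 (1.3 equiv), toluene (0.3 M), 100–110 °C, sealed tube, argon
Reagents that add atoms: none
Why: Danheiser benzannulation: heating opens 21 by four-electron electrocyclic ring opening (the C4 substituent rotating outward) to vinylketene 32, which adds the electron-rich alkyne 31 in a [2+2] cycloaddition to give 33; a second four-electron opening gives dienylketene 34, six-electron disrotatory electrocyclisation closes ring B as cyclohexadienone 35, and tautomerisation gives phenol 36. The closest known reaction type is the thermal union of cyclobutenones with silyl ynol ethers to monosilylated resorcinols; the benzyloxy group on C3 of 21 is a spectator that ends as the C2 ether of ring B, and thermal opening of 3-alkoxycyclobutenones to vinylketenes is established. Ring B is the only ring formed; it is closed by the 6π electrocyclisation (bond C3–C4) after C4–C5 and C6–C1 have been made in the cycloaddition. No stereocentre is created: the centre of racemic 21 and those of 33 and 35 disappear on aromatisation. The selectivity needed is regiochemical and is set by polarity: the electrophilic ketene carbon (C4) bonds to the nucleophilic β-carbon of the ynol ether, which carries the ring C methylene, so the silyloxy carbon (C6) ends meta to the new hydroxyl and next to the free C1. The medium is neutral and aprotic, so neither methylene bridge can migrate, and the order ring A, ring B, ring C follows from the two precursors alone. A slight excess of 21 allows for ketene dimerisation, and the hindered phenol of 36, flanked by both arylmethyl groups, should resist acylation by 32.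

Step 17
Reactants: 36 the benzannulation phenol
Product: 37 4-(ArA-methyl)-5-(benzyloxy)-2-(ArC′-methyl)benzene-1,3-diol
Conditions: TBAF (3 equiv), AcOH (3 equiv), THF, 0 °C to rt
Reagents that add atoms: none
Why: Fluoride-mediated desilylation cleaves the aryl silyl ether and the silyl enol ether in one operation; the buffer protonates the phenoxide and the enolate, which returns the ring C butanoyl group, while benzyl ethers and both diarylmethane links are inert.

Step 18
Reactants: 37 4-(ArA-methyl)-5-(benzyloxy)-2-(ArC′-methyl)benzene-1,3-diol
Product: 38 1-[3-(ArA-methyl)-2-(benzyloxy)-4,6-dihydroxy-5-(ArC′-methyl)phenyl]ethan-1-one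
Conditions: Ac2O (1.5 equiv), BF3·OEt2, CH2Cl2, 0 °C to rt; aq. NaHCO3
Reagents that add atoms: acetic anhydride, CC(=O)OC(C)=O
Why: Friedel–Crafts C-acetylation of a resorcinol-type ring; C1 of ring B is the only unsubstituted carbon of the three core rings, lies between a hydroxyl and a benzyloxy group and para to the second hydroxyl, so attack is unambiguous and fast, and the new ketone is stabilised by chelation to the neighbouring hydroxyl.

Step 19
Reactants: 38 the acetylated pentabenzyl ether
Product: 39 1-[3-({3-acetyl-5-[(3-butanoyl-2,6-dihydroxy-4-methoxy-5-methylphenyl)methyl]-2,4,6-trihydroxyphenyl}methyl)-2,6-dihydroxy-4-methoxy-5-methylphenyl]butan-1-one (CNP0184345.0)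
Conditions: H2 (1 atm), Pd/C (10 %), EtOAc–MeOH, rt, degassed solvents
Reagents that add atoms: none
Why: Hydrogenolysis of the five benzyl ethers; the ortho-hydroxy aryl ketones, the methyl ethers and the diarylmethane links are stable to palladium on carbon at ambient pressure, and the neutral medium avoids bridge scrambling in the free polyphenol.

## Compound list

1 | 2-methylbenzene-1,3,5-triol | Cc1c(O)cc(O)cc1O | starting material
2 | butanoyl chloride | CCCC(=O)Cl | starting material
3 | 1-(2,4,6-trihydroxy-3-methylphenyl)butan-1-one | CCCC(=O)c1c(O)cc(O)c(C)c1O | intermediate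
4 | 1-(2,6-dihydroxy-4-methoxy-3-methylphenyl)butan-1-one (aspidinol) | CCCC(=O)c1c(O)cc(OC)c(C)c1O | intermediate
5 | [(3-butanoyl-2,4-dihydroxy-6-methoxy-5-methylphenyl)methylidene]dimethylammonium chloride (not isolated) | CCCC(=O)c1c(O)c(C=[N+](C)C)c(OC)c(C)c1O.[Cl-] | intermediate
6 | 3-butanoyl-2,4-dihydroxy-6-methoxy-5-methylbenzaldehyde | CCCC(=O)c1c(O)c(C=O)c(OC)c(C)c1O | intermediate
7 | 2,4-bis(benzyloxy)-3-butanoyl-6-methoxy-5-methylbenzaldehyde | CCCC(=O)c1c(OCc2ccccc2)c(C=O)c(OC)c(C)c1OCc1ccccc1 | intermediate
8 | Meldrum's acid (2,2-dimethyl-1,3-dioxane-4,6-dione) | CC1(C)OC(=O)CC(=O)O1 | starting material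
9 | 5-(ArA-methylidene)-2,2-dimethyl-1,3-dioxane-4,6-dione (not isolated) | CCCC(=O)c1c(OCc2ccccc2)c(C=C2C(=O)OC(C)(C)OC2=O)c(OC)c(C)c1OCc1ccccc1 | intermediate
10 | 5-(ArA-methyl)-2,2-dimethyl-1,3-dioxane-4,6-dione (not isolated) | CCCC(=O)c1c(OCc2ccccc2)c(CC2C(=O)OC(C)(C)OC2=O)c(OC)c(C)c1OCc1ccccc1 | intermediate
11 | 3-(ArA)propanoic acid | CCCC(=O)c1c(OCc2ccccc2)c(CCC(=O)O)c(OC)c(C)c1OCc1ccccc1 | intermediate
12 | 3-(ArA)propanoyl chloride | CCCC(=O)c1c(OCc2ccccc2)c(CCC(=O)Cl)c(OC)c(C)c1OCc1ccccc1 | intermediate
13 | benzyl alcohol | OCc1ccccc1 | starting material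
14 | trichloroethene | ClC=C(Cl)Cl | starting material
15 | dichloroethyne (not isolated) | ClC#CCl | intermediate
16 | benzyl (E)-1,2-dichlorovinyl ether | Cl/C=C(/Cl)OCc1ccccc1 | intermediate
17 | chloroethynyl benzyl ether (not isolated) | ClC#COCc1ccccc1 | intermediate
18 | lithium benzyloxyacetylide (not isolated) | [Li]C#COCc1ccccc1 | intermediate
19 | benzyl ethynyl ether | C#COCc1ccccc1 | intermediate
20 | 3-(ArA)prop-1-en-1-one, the ketene (not isolated) | O=C=CCc1c(OCc2ccccc2)c(C(=O)CCC)c(OCc2ccccc2)c(C)c1OC | intermediate
21 | racemic 3-(benzyloxy)-4-(ArA-methyl)cyclobut-2-en-1-one | O=C1C=C(OCc2ccccc2)C1Cc1c(OCc2ccccc2)c(C(=O)CCC)c(OCc2ccccc2)c(C)c1OC | intermediate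
22 | 1-[2,4-bis(benzyloxy)-6-hydroxy-5-methylphenyl]butan-1-one | CCCC(=O)c1c(OCc2ccccc2)cc(OCc2ccccc2)c(C)c1O | intermediate
23 | 1-[2,4-bis(benzyloxy)-6-methoxy-5-methylphenyl]butan-1-one | CCCC(=O)c1c(OCc2ccccc2)cc(OCc2ccccc2)c(C)c1OC | intermediate
24 | 1-[2,4-bis(benzyloxy)-3-bromo-6-methoxy-5-methylphenyl]butan-1-one | CCCC(=O)c1c(OCc2ccccc2)c(Br)c(OCc2ccccc2)c(C)c1OC | intermediate
25 | potassium (1Z)-1-[2,4-bis(benzyloxy)-3-bromo-6-methoxy-5-methylphenyl]but-1-en-1-olate (not isolated) | CC/C=C(\[O-])c1c(OC)c(C)c(OCc2ccccc2)c(Br)c1OCc1ccccc1.[K+] | intermediate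
26 | [(1Z)-1-(2,4-bis(benzyloxy)-3-bromo-6-methoxy-5-methylphenyl)but-1-en-1-yl]oxy-triisopropylsilane | CC/C=C(\O[Si](C(C)C)(C(C)C)C(C)C)c1c(OC)c(C)c(OCc2ccccc2)c(Br)c1OCc1ccccc1 | intermediate
27 | bromo(2-ethoxy-2-oxoethyl)zinc | CCOC(=O)C[Zn]Br | starting material
28 | ethyl (ArC)acetate | CC/C=C(\O[Si](C(C)C)(C(C)C)C(C)C)c1c(OC)c(C)c(OCc2ccccc2)c(CC(=O)OCC)c1OCc1ccccc1 | intermediate
29 | lithium 1,1-dibromo-3-(ArC)prop-1-en-2-olate (not isolated) | CC/C=C(\O[Si](C(C)C)(C(C)C)C(C)C)c1c(OC)c(C)c(OCc2ccccc2)c(CC(O[Li])=C(Br)Br)c1OCc1ccccc1 | intermediate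
30 | lithium 3-(ArC)prop-1-yn-1-olate (not isolated) | CC/C=C(\O[Si](C(C)C)(C(C)C)C(C)C)c1c(OC)c(C)c(OCc2ccccc2)c(CC#CO[Li])c1OCc1ccccc1 | intermediate
31 | [3-(ArC)prop-1-yn-1-yl]oxy-triisopropylsilane | CC/C=C(\O[Si](C(C)C)(C(C)C)C(C)C)c1c(OC)c(C)c(OCc2ccccc2)c(CC#CO[Si](C(C)C)(C(C)C)C(C)C)c1OCc1ccccc1 | intermediate
32 | (3Z)-3-(benzyloxy)-5-(ArA)penta-1,3-dien-1-one (not isolated) | O=C=C/C(OCc1ccccc1)=C/Cc1c(OCc2ccccc2)c(C(=O)CCC)c(OCc2ccccc2)c(C)c1OC | intermediate
33 | racemic 4-[(1Z)-1-(benzyloxy)-3-(ArA)prop-1-en-1-yl]-2-(ArC-methyl)-3-(triisopropylsilyloxy)cyclobut-2-en-1-one (not isolated) | O=C1C(Cc2c(OCc3ccccc3)c(C)c(OC)c(/C(O[Si](C(C)C)(C(C)C)C(C)C)=C/CC)c2OCc2ccccc2)=C(O[Si](C(C)C)(C(C)C)C(C)C)C1/C(OCc1ccccc1)=C/Cc1c(OCc2ccccc2)c(C(=O)CCC)c(OCc2ccccc2)c(C)c1OC | intermediate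
34 | (3E,5Z)-5-(benzyloxy)-7-(ArA)-2-(ArC-methyl)-3-(triisopropylsilyloxy)hepta-1,3,5-trien-1-one (not isolated) | O=C=C(Cc1c(OCc2ccccc2)c(C)c(OC)c(/C(O[Si](C(C)C)(C(C)C)C(C)C)=C/CC)c1OCc1ccccc1)/C(O[Si](C(C)C)(C(C)C)C(C)C)=C\C(OCc1ccccc1)=C\Cc1c(OCc2ccccc2)c(C(=O)CCC)c(OCc2ccccc2)c(C)c1OC | intermediate
35 | racemic 6-(ArA-methyl)-5-(benzyloxy)-2-(ArC-methyl)-3-(triisopropylsilyloxy)cyclohexa-2,4-dien-1-one (not isolated) | O=C1C(Cc2c(OCc3ccccc3)c(C)c(OC)c(/C(O[Si](C(C)C)(C(C)C)C(C)C)=C/CC)c2OCc2ccccc2)=C(O[Si](C(C)C)(C(C)C)C(C)C)C=C(OCc2ccccc2)C1Cc1c(OCc2ccccc2)c(C(=O)CCC)c(OCc2ccccc2)c(C)c1OC | intermediate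
36 | 6-(ArA-methyl)-5-(benzyloxy)-2-(ArC-methyl)-3-(triisopropylsilyloxy)phenol | CC/C=C(\O[Si](C(C)C)(C(C)C)C(C)C)c1c(OC)c(C)c(OCc2ccccc2)c(Cc2c(O)c(Cc3c(OCc4ccccc4)c(C(=O)CCC)c(OCc4ccccc4)c(C)c3OC)c(OCc3ccccc3)cc2O[Si](C(C)C)(C(C)C)C(C)C)c1OCc1ccccc1 | intermediate
37 | 4-(ArA-methyl)-5-(benzyloxy)-2-(ArC′-methyl)benzene-1,3-diol | CCCC(=O)c1c(OC)c(C)c(OCc2ccccc2)c(Cc2c(O)c(Cc3c(OCc4ccccc4)c(C(=O)CCC)c(OCc4ccccc4)c(C)c3OC)c(OCc3ccccc3)cc2O)c1OCc1ccccc1 | intermediate
38 | 1-[3-(ArA-methyl)-2-(benzyloxy)-4,6-dihydroxy-5-(ArC′-methyl)phenyl]ethan-1-one | CCCC(=O)c1c(OC)c(C)c(OCc2ccccc2)c(Cc2c(O)c(Cc3c(OCc4ccccc4)c(C(=O)CCC)c(OCc4ccccc4)c(C)c3OC)c(OCc3ccccc3)c(C(C)=O)c2O)c1OCc1ccccc1 | intermediate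
39 | 1-[3-({3-acetyl-5-[(3-butanoyl-2,6-dihydroxy-4-methoxy-5-methylphenyl)methyl]-2,4,6-trihydroxyphenyl}methyl)-2,6-dihydroxy-4-methoxy-5-methylphenyl]butan-1-one (CNP0184345.0) | CCCC(=O)c1c(O)c(C)c(OC)c(Cc2c(O)c(Cc3c(O)c(C)c(OC)c(C(=O)CCC)c3O)c(O)c(C(C)=O)c2O)c1O | target

## Step count and risk

Total step count: 19. Longest linear sequence: 11 steps (steps 1, 2, 3, 4, 5, 6, 9, 16, 17, 18, 19; the ring C arm, steps 1, 10–15, 16–19, is equally long).

Least certain steps:

**Step 16 (key step).** The most likely failure is a mismatch of thermal thresholds. The alkoxy-substituted cyclobutenone 21 is a vinylogous ester and may open only at temperatures at which the silyl ynol ether 31 isomerises, or at which vinylketene 32 dimerises or acylates the product phenol. A 1,5-hydrogen shift in 32 is a lesser risk, because the C4 substituent rotates outward. The fallback reverses the order in which the two ynol ethers are used. Acid chloride 12 is dehydrochlorinated (Et3N, Et2O, 0 °C to rt) in the presence of 31, so that the valuable ynol ether is consumed at room temperature in a ketene [2+2] cycloaddition, giving the 2,4-disubstituted racemic 4-(ArA-methyl)-2-(ArC-methyl)-3-(triisopropylsilyloxy)cyclobut-2-en-1-one F1. F1 is then heated in toluene with an excess of the small ynol ether 19, added in portions (or its ring opening is triggered by irradiation at room temperature before warming), to give the isomeric phenol 2-(ArA-methyl)-5-(benzyloxy)-4-(ArC-methyl)-3-(triisopropylsilyloxy)phenol F2. F2 has the same three ring B oxygens and the same two bridges as 36; only the positions of benzyl, silyl and free hydroxyl differ. Buffered TBAF gives 4-(ArA-methyl)-6-(benzyloxy)-2-(ArC′-methyl)benzene-1,3-diol F3, acetylation as in step 18 gives 1-[5-(ArA-methyl)-2-(benzyloxy)-4,6-dihydroxy-3-(ArC′-methyl)phenyl]ethan-1-one F4, and hydrogenolysis as in step 19 comes back to the route at the target 39.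

**Step 18.** The most likely failure is acid-induced side reaction before C-acylation is complete: O-acetylation of the hindered hydroxyls, Lewis-acid debenzylation next to the ketones with transfer of benzyl cations to C1, or ipso-protonation and cleavage of a bridge. The fallback avoids the Lewis acid and sets out from 37. Bromination at C1 (NBS, CH2Cl2, −20 °C) gives the ring B bromide 4-(ArA-methyl)-5-(benzyloxy)-6-bromo-2-(ArC′-methyl)benzene-1,3-diol F5. Stille coupling with tributyl(1-ethoxyvinyl)stannane (Pd(PPh3)4, toluene, 90 °C) gives the enol ether 4-(ArA-methyl)-5-(benzyloxy)-6-(1-ethoxyvinyl)-2-(ArC′-methyl)benzene-1,3-diol F6. Brief hydrolysis (1 M HCl, THF, rt) comes back to the route at 38.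

**Step 15.** The most likely failure is enolisation of the arylacetate by the lithium amide or the carbenoid in place of carbonyl addition, or attack of excess alkyllithium on benzyl ethers (Wittig rearrangement) during warming. The fallback sets out from 28. DIBAL-H (CH2Cl2, −78 °C) gives (ArC)acetaldehyde F7. Ohira–Bestmann homologation (dimethyl (1-diazo-2-oxopropyl)phosphonate, K2CO3, MeOH, 0 °C to rt) gives the terminal alkyne 3-(ArC)prop-1-yne F8. Deprotonation (LiHMDS, THF, −78 °C) gives lithium 3-(ArC)prop-1-yn-1-ide F9, which is oxidised with lithium tert-butyl peroxide (−78 to 0 °C) to ynolate 30; O-silylation with TIPSOTf comes back to the route at 31.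

**Step 9.** The most likely failure is loss of the terminal benzyl ynol ether 19 by rearrangement or polymerisation before it meets the ketene, together with dimerisation of the aldoketene 20 or lactonisation of 12 onto its ortho benzyloxy group. The fallback sets out from 12 and uses commercial ethoxyethyne in the cycloaddition (Et3N, Et2O, rt), giving racemic 3-ethoxy-4-(ArA-methyl)cyclobut-2-en-1-one F10. Acid-catalysed vinylogous transesterification with benzyl alcohol 13 (PPTS, toluene, 4 Å molecular sieves, 50 °C) comes back to the route at 21. The exchange cannot move the double bond, because the alternative dienol would be a cyclobutadiene.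

## Further compounds

F1 | step 16 | racemic 4-(ArA-methyl)-2-(ArC-methyl)-3-(triisopropylsilyloxy)cyclobut-2-en-1-one | O=C1C(Cc2c(OCc3ccccc3)c(C)c(OC)c(/C(O[Si](C(C)C)(C(C)C)C(C)C)=C/CC)c2OCc2ccccc2)=C(O[Si](C(C)C)(C(C)C)C(C)C)C1Cc1c(OCc2ccccc2)c(C(=O)CCC)c(OCc2ccccc2)c(C)c1OC
F2 | step 16 | 2-(ArA-methyl)-5-(benzyloxy)-4-(ArC-methyl)-3-(triisopropylsilyloxy)phenol | Oc1cc(OCc2ccccc2)c(Cc2c(OCc3ccccc3)c(C)c(OC)c(/C(O[Si](C(C)C)(C(C)C)C(C)C)=C/CC)c2OCc2ccccc2)c(O[Si](C(C)C)(C(C)C)C(C)C)c1Cc1c(OCc2ccccc2)c(C(=O)CCC)c(OCc2ccccc2)c(C)c1OC
F3 | step 16 | 4-(ArA-methyl)-6-(benzyloxy)-2-(ArC′-methyl)benzene-1,3-diol | Oc1cc(OCc2ccccc2)c(Cc2c(OCc3ccccc3)c(C)c(OC)c(C(=O)CCC)c2OCc2ccccc2)c(O)c1Cc1c(OCc2ccccc2)c(C(=O)CCC)c(OCc2ccccc2)c(C)c1OC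
F4 | step 16 | 1-[5-(ArA-methyl)-2-(benzyloxy)-4,6-dihydroxy-3-(ArC′-methyl)phenyl]ethan-1-one | CC(=O)c1c(O)c(Cc2c(OCc3ccccc3)c(C(=O)CCC)c(OCc3ccccc3)c(C)c2OC)c(O)c(Cc2c(OCc3ccccc3)c(C)c(OC)c(C(=O)CCC)c2OCc2ccccc2)c1OCc1ccccc1
F5 | step 18 | 4-(ArA-methyl)-5-(benzyloxy)-6-bromo-2-(ArC′-methyl)benzene-1,3-diol | CCCC(=O)c1c(OC)c(C)c(OCc2ccccc2)c(Cc2c(O)c(Cc3c(OCc4ccccc4)c(C(=O)CCC)c(OCc4ccccc4)c(C)c3OC)c(OCc3ccccc3)c(Br)c2O)c1OCc1ccccc1
F6 | step 18 | 4-(ArA-methyl)-5-(benzyloxy)-6-(1-ethoxyvinyl)-2-(ArC′-methyl)benzene-1,3-diol | CCCC(=O)c1c(OC)c(C)c(OCc2ccccc2)c(Cc2c(O)c(Cc3c(OCc4ccccc4)c(C(=O)CCC)c(OCc4ccccc4)c(C)c3OC)c(OCc3ccccc3)c(C(=C)OCC)c2O)c1OCc1ccccc1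
F7 | step 15 | (ArC)acetaldehyde | CC/C=C(\O[Si](C(C)C)(C(C)C)C(C)C)c1c(OC)c(C)c(OCc2ccccc2)c(CC=O)c1OCc1ccccc1
F8 | step 15 | 3-(ArC)prop-1-yne | CC/C=C(\O[Si](C(C)C)(C(C)C)C(C)C)c1c(OC)c(C)c(OCc2ccccc2)c(CC#C)c1OCc1ccccc1
F9 | step 15 | lithium 3-(ArC)prop-1-yn-1-ide | CC/C=C(\O[Si](C(C)C)(C(C)C)C(C)C)c1c(OC)c(C)c(OCc2ccccc2)c(CC#C[Li])c1OCc1ccccc1
F10 | step 9 | racemic 3-ethoxy-4-(ArA-methyl)cyclobut-2-en-1-one | CCOC1=CC(=O)C1Cc1c(OCc2ccccc2)c(C(=O)CCC)c(OCc2ccccc2)c(C)c1OC
A1 | alternative 1 | 4-methoxy-3-methyl-6-[2-(ring B aryl)ethyl]-2H-pyran-2-one carrying the benzylated A–B unit | COc1cc(CCc2c(OCc3ccccc3)c(Cc3c(OCc4ccccc4)c(C(=O)CCC)c(OCc4ccccc4)c(C)c3OC)c(OCc3ccccc3)c(C(C)=O)c2OCc2ccccc2)oc(=O)c1C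
A2 | alternative 1 | ring C resorcinol with free butanoyl carbon, joined to benzylated rings A and B | COc1cc(O)c(Cc2c(OCc3ccccc3)c(Cc3c(OCc4ccccc4)c(C(=O)CCC)c(OCc4ccccc4)c(C)c3OC)c(OCc3ccccc3)c(C(C)=O)c2OCc2ccccc2)c(O)c1C
A3 | alternative 2 | racemic 2-methyl-3-(triisopropylsilyloxy)-4-(ring B arylmethyl)cyclobut-2-en-1-one carrying the benzylated A–B unit | O=C1C(C)=C(O[Si](C(C)C)(C(C)C)C(C)C)C1Cc1c(OCc2ccccc2)c(Cc2c(OCc3ccccc3)c(C(=O)CCC)c(OCc3ccccc3)c(C)c2OC)c(OCc2ccccc2)c(C(C)=O)c1OCc1ccccc1
A4 | alternative 2 | methoxyethyne | COC#C
A5 | alternative 2 | ring C phenol with silyl ether and free butanoyl carbon, joined to benzylated rings A and B | COc1cc(O)c(Cc2c(OCc3ccccc3)c(Cc3c(OCc4ccccc4)c(C(=O)CCC)c(OCc4ccccc4)c(C)c3OC)c(OCc3ccccc3)c(C(C)=O)c2OCc2ccccc2)c(O[Si](C(C)C)(C(C)C)C(C)C)c1C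
A6 | alternative 3 | racemic 3-methoxy-4-methyl-2-(ring B arylmethyl)cyclobut-2-en-1-one carrying the benzylated B–C unit | O=C1C(Cc2c(OCc3ccccc3)c(C(C)=O)c(OCc3ccccc3)c(Cc3c(OCc4ccccc4)c(C)c(OC)c(C(=O)CCC)c3OCc3ccccc3)c2OCc2ccccc2)=C(OC)C1C
A7 | alternative 3 | (triisopropylsilyloxy)ethyne | CC(C)[Si](OC#C)(C(C)C)C(C)C
A8 | alternative 3 | ring A phenol with silyl ether and free butanoyl carbon, joined to benzylated rings B and C | Cc1c(O)cc(O[Si](C(C)C)(C(C)C)C(C)C)c(Cc2c(OCc3ccccc3)c(C(C)=O)c(OCc3ccccc3)c(Cc3c(OCc4ccccc4)c(C)c(OC)c(C(=O)CCC)c3OCc3ccccc3)c2OCc2ccccc2)c1OC
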